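**Plan**

1. The target is epiguibourtinidol-(4β→8)-(−)-epicatechin. The upper unit (rings A, B, C; atoms O1, C2, C3, C4, C4a, C8a) is 2,3-cis-3,4-trans (2R,3R,4R); the lower unit (rings D, E, F) is (2R,3R).
2. Retrosynthesis: first remove the seven benzyl ethers and the benzoyl group on O3; then cut O1–C2 and C3–C4 of ring C together (retro oxa-[4+2]) to an ortho-quinone methide and (Z)-2-[4-(benzyloxy)phenyl]ethenyl benzoate; then cut the C4–C8 bond to ring D (aryllithium plus salicylaldehyde).
3. Enabling feature: O1 and C4 sit ortho to each other on resorcinol ring A (at C8a and C4a) and C4 is doubly benzylic (rings A and D), so ring A plus C4 is a latent heterodiene O1=C8a–C4a=C4. C2=C3 is a styrene made nucleophilic at C3 by the para oxygen of ring B.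
4. Forward: rings D, E, F come from (−)-epicatechin (benzylation, C8 bromination, Br–Li exchange); C4 and ring A are attached by addition to 4-(benzyloxy)-2-hydroxybenzaldehyde; ring C is closed last by the cycloaddition; then deprotection.
5. Stereochemistry: lower C2/C3 from the chiral pool; C2/C3 cis from the Z alkene (suprafacial addition); C3/C4 trans from exo approach; absolute sense (4R) from a chiral phosphoric acid. The benzoyl group on O3 is the helper that carries the C3 oxygen through the cycloaddition and is removed in step 7.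

Key step: step 6

Remark: step 6 is written for the phosphoric acid antipode that leads to 4R.

**Route**

Step 1
Reactants: 1 (−)-epicatechin
Product: 2 5,7,3',4'-tetra-O-benzyl-(−)-epicatechin, (2R,3R)-5,7-bis(benzyloxy)-2-[3,4-bis(benzyloxy)phenyl]chroman-3-ol
Conditions: BnBr (4.2 equiv), K2CO3 (4.5 equiv), DMF, 0 °C → rt, Ar
Reagents that add atoms: benzyl bromide BrCc1ccccc1
Why: Williamson etherification; carbonate deprotonates only the four phenols, so the secondary 3-OH stays free and C2/C3 are untouched.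

Step 2
Reactants: 2 5,7,3',4'-tetra-O-benzyl-(−)-epicatechin
Product: 3 8-bromo-5,7,3',4'-tetra-O-benzyl-(−)-epicatechin
Conditions: NBS (1.0 equiv), CH2Cl2, −78 °C → rt
Reagents that add atoms: N-bromosuccinimide O=C1CCC(=O)N1Br
Why: Electrophilic aromatic bromination; C8 of the trioxygenated ring D is the most nucleophilic and accessible position of a tetra-O-benzyl flavan-3-ol, so one equivalent should brominate there selectively.

Step 3
Reactants: 3 8-bromo-5,7,3',4'-tetra-O-benzyl-(−)-epicatechin
Product: 4 8-bromo-3,5,7,3',4'-penta-O-benzyl-(−)-epicatechin, (2R,3R)-3,5,7-tris(benzyloxy)-2-[3,4-bis(benzyloxy)phenyl]-8-bromochromane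
Conditions: NaH (1.3 equiv), BnBr (1.2 equiv), DMF, 0 °C → rt
Reagents that add atoms: benzyl bromide BrCc1ccccc1
Why: Williamson etherification of the 3-alkoxide removes the only acidic proton before lithiation; no stereocentre is affected.

Step 4
Reactants: 4 8-bromo-3,5,7,3',4'-penta-O-benzyl-(−)-epicatechin; 5 4-(benzyloxy)-2-hydroxybenzaldehyde
Product: 8 [4-(benzyloxy)-2-hydroxyphenyl](3,5,7,3',4'-penta-O-benzylepicatechin-8-yl)methanol (both carbinol epimers), via 8-lithio-penta-O-benzylepicatechin 6 (not isolated), via sodium 5-(benzyloxy)-2-formylphenolate 7 (not isolated)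
Conditions: 4, n-BuLi (1.05 equiv), THF, −78 °C; then 7 [from 5, NaH (1.0 equiv), THF, 0 °C], −78 → 0 °C; H2O; chromatography on Et3N-deactivated silica
Reagents that add atoms: none
Why: Bromine–lithium exchange followed by aryllithium addition to an aldehyde whose phenol is masked in situ as the phenoxide; the new carbinol centre is uncontrolled and irrelevant because it becomes sp2 in step 6.

Step 5
Reactants: 9 1-(benzyloxy)-4-ethynylbenzene
Product: 10 (Z)-2-[4-(benzyloxy)phenyl]ethenyl benzoate
Conditions: PhCO2H (1.1 equiv), Ru(η3-CH2C(CH3)CH2)2(Ph2P(CH2)4PPh2) (3 mol %), toluene, 65 °C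
Reagents that add atoms: benzoic acid OC(=O)c1ccccc1
Why: Ruthenium-catalysed anti-Markovnikov addition of a carboxylic acid to a terminal alkyne via a ruthenium vinylidene, which delivers the carboxylate trans to the metal and should give the Z enol ester.

Step 6
Reactants: 8 [4-(benzyloxy)-2-hydroxyphenyl](penta-O-benzylepicatechin-8-yl)methanol; 10 (Z)-2-[4-(benzyloxy)phenyl]ethenyl benzoate
Product: 12 (2R,3R,4R)-7-(benzyloxy)-2-[4-(benzyloxy)phenyl]-4-[(2R,3R)-3,5,7-tris(benzyloxy)-2-[3,4-bis(benzyloxy)phenyl]chroman-8-yl]chroman-3-yl benzoate, via (E)-ortho-quinone methide 11 (not isolated)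
Conditions: 3,3'-bis(2,4,6-triisopropylphenyl)-1,1'-binaphthyl-2,2'-diyl hydrogen phosphate (10 mol %, whichever antipode gives 4R), 10 (3 equiv), 4 Å MS, CH2Cl2 (0.02 M), −20 °C → rt, 8 added over 6 h
Reagents that add atoms: none
Why: Proposed new method: the phosphoric acid dehydrates 8 to the (E)-ortho-quinone methide 11 and holds it by hydrogen bonds while its heterodiene O1=C8a–C4a=C4 adds to the C=C of 10 in a concerted, asynchronous inverse-electron-demand oxa-[4+2] cycloaddition in which C3–C4 bonding leads and O1–C2 bonding follows; the closest known reaction type is the Brønsted-acid-catalysed [4+2] cycloaddition of ortho-quinone methides from ortho-hydroxybenzhydrols with styrenes and β-alkylstyrenes to give 2-arylchromans, which has not been shown for a β-acyloxystyrene. Ring C is the only ring closed, by an intermolecular [4π+2π] closure that is suprafacial on both partners, so the Z geometry of 10 becomes the 2,3-cis relationship. The regiochemistry (aryl at C2, benzoyloxy at C3) requires the styrene polarisation to override the enol-ester polarisation, and the para-benzyloxy group of ring B secures this because charge developing at C2 is then 4-alkoxybenzylic, whereas the reverse orientation would build a poorly stabilised acyloxycarbenium centre. The 3,4-trans relationship comes from exo approach to the E diene: around the leading C3–C4 bond the small C3 hydrogen takes the crowded slot between C4a and the twisted 2,6-dioxygenated ring D, so the benzoyloxy group and the cis aryl ring point away from ring A. The absolute configuration at C4 (R, and with it 2R,3R) is controlled by the chiral phosphate, which shields one face of the bound methide; the opposite-face adduct is a diastereomer because of the epicatechin unit and can be removed by chromatography. The step also needs chemoselectivity over self-arylation of 11 at C6 of ring D of a second molecule, secured by slow addition of 8 into excess 10 at high dilution.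

Step 7
Reactants: 12 protected dimer 3-O-benzoate
Product: 13 (2R,3R,4R)-7-(benzyloxy)-2-[4-(benzyloxy)phenyl]-4-[(2R,3R)-3,5,7-tris(benzyloxy)-2-[3,4-bis(benzyloxy)phenyl]chroman-8-yl]chroman-3-ol
Conditions: NaOCH3 (0.3 equiv), CH3OH/THF 1:1, rt → 40 °C
Reagents that add atoms: none
Why: Base-catalysed transesterification (Zemplén type) frees O3 with retention, since only the acyl C–O bond is broken; benzyl ethers and all stereocentres are inert.

Step 8
Reactants: 13 hepta-O-benzyl dimer
Product: 14 epiguibourtinidol-(4β→8)-epicatechin (target)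
Conditions: H2 (1 atm), Pd(OH)2/C, THF/CH3OH/H2O, rt
Reagents that add atoms: none
Why: Hydrogenolysis of the seven benzyl ethers under neutral conditions; the cyclic benzylic C2–O1 ethers and the C4–C8 bond of a 5-deoxy upper unit are expected to survive, as they do in debenzylations of benzylated proanthocyanidins.

**Compound list**

1 | (−)-epicatechin, (2R,3R)-2-(3,4-dihydroxyphenyl)chromane-3,5,7-triol | c1c(O)cc(O)c2c1O[C@H](c1ccc(O)c(O)c1)[C@H](O)C2 | starting material
2 | 5,7,3',4'-tetra-O-benzyl-(−)-epicatechin | c1c(OCc5ccccc5)cc(OCc5ccccc5)c2c1O[C@H](c1ccc(OCc5ccccc5)c(OCc5ccccc5)c1)[C@H](O)C2 | intermediate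
3 | 8-bromo-5,7,3',4'-tetra-O-benzyl-(−)-epicatechin | Brc1c(OCc5ccccc5)cc(OCc5ccccc5)c2c1O[C@H](c1ccc(OCc5ccccc5)c(OCc5ccccc5)c1)[C@H](O)C2 | intermediate
4 | 8-bromo-3,5,7,3',4'-penta-O-benzyl-(−)-epicatechin | Brc1c(OCc5ccccc5)cc(OCc5ccccc5)c2c1O[C@H](c1ccc(OCc5ccccc5)c(OCc5ccccc5)c1)[C@H](OCc5ccccc5)C2 | intermediate
5 | 4-(benzyloxy)-2-hydroxybenzaldehyde | O=Cc1ccc(OCc2ccccc2)cc1O | starting material
6 | 8-lithio-3,5,7,3',4'-penta-O-benzyl-(−)-epicatechin | [Li]c1c(OCc5ccccc5)cc(OCc5ccccc5)c2c1O[C@H](c1ccc(OCc5ccccc5)c(OCc5ccccc5)c1)[C@H](OCc5ccccc5)C2 | intermediate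
7 | sodium 5-(benzyloxy)-2-formylphenolate | [Na+].[O-]c1cc(OCc2ccccc2)ccc1C=O | intermediate
8 | [4-(benzyloxy)-2-hydroxyphenyl][(2R,3R)-3,5,7-tris(benzyloxy)-2-[3,4-bis(benzyloxy)phenyl]chroman-8-yl]methanol, both carbinol epimers | OC(c1ccc(OCc5ccccc5)cc1O)c1c(OCc5ccccc5)cc(OCc5ccccc5)c2c1O[C@H](c1ccc(OCc5ccccc5)c(OCc5ccccc5)c1)[C@H](OCc5ccccc5)C2 | intermediate
9 | 1-(benzyloxy)-4-ethynylbenzene | C#Cc1ccc(OCc2ccccc2)cc1 | starting material
10 | (Z)-2-[4-(benzyloxy)phenyl]ethenyl benzoate | O=C(O/C=C\c1ccc(OCc2ccccc2)cc1)c1ccccc1 | intermediate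
11 | (6E)-3-(benzyloxy)-6-{[(2R,3R)-3,5,7-tris(benzyloxy)-2-[3,4-bis(benzyloxy)phenyl]chroman-8-yl]methylidene}cyclohexa-2,4-dien-1-one | O=C1C=C(OCc5ccccc5)C=C/C1=C\c1c(OCc5ccccc5)cc(OCc5ccccc5)c2c1O[C@H](c1ccc(OCc5ccccc5)c(OCc5ccccc5)c1)[C@H](OCc5ccccc5)C2 | intermediate
12 | (2R,3R,4R)-7-(benzyloxy)-2-[4-(benzyloxy)phenyl]-4-[(2R,3R)-3,5,7-tris(benzyloxy)-2-[3,4-bis(benzyloxy)phenyl]chroman-8-yl]chroman-3-yl benzoate | c5ccccc5COc1ccc([C@H]2Oc3cc(OCc5ccccc5)ccc3[C@H](c3c(OCc5ccccc5)cc(OCc5ccccc5)c4c3O[C@H](c3ccc(OCc5ccccc5)c(OCc5ccccc5)c3)[C@H](OCc5ccccc5)C4)[C@H]2OC(=O)c5ccccc5)cc1 | intermediate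
13 | (2R,3R,4R)-7-(benzyloxy)-2-[4-(benzyloxy)phenyl]-4-[(2R,3R)-3,5,7-tris(benzyloxy)-2-[3,4-bis(benzyloxy)phenyl]chroman-8-yl]chroman-3-ol | c5ccccc5COc1ccc([C@H]2Oc3cc(OCc5ccccc5)ccc3[C@H](c3c(OCc5ccccc5)cc(OCc5ccccc5)c4c3O[C@H](c3ccc(OCc5ccccc5)c(OCc5ccccc5)c3)[C@H](OCc5ccccc5)C4)[C@H]2O)cc1 | intermediate
14 | (2R,3R,4R)-2-(4-hydroxyphenyl)-4-[(2R,3R)-2-(3,4-dihydroxyphenyl)-3,5,7-trihydroxychroman-8-yl]chromane-3,7-diol | Oc1ccc([C@H]2Oc3cc(O)ccc3[C@H](c3c(O)cc(O)c4c3O[C@H](c3ccc(O)c(O)c3)[C@H](O)C4)[C@H]2O)cc1 | target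

**Summary**

Total steps: 8. Longest linear sequence: 7 (steps 1, 2, 3, 4, 6, 7, 8); step 5 is a one-step side branch.

**Steps most likely to fail**

1. Step 6. The cycloaddition may become stepwise, so that rotation in the benzylic cation or participation of the benzoate carbonyl erodes the Z geometry towards the 2,3-trans series. The enol-ester polarisation may also win (reversed regiochemistry), the endo approach may compete, facial discrimination by the catalyst may be poor, or the quinone methide may be consumed by self-arylation. Fallback with known chemistry, forming the two bonds one after the other; it sets out from 8 and returns at 12. Commercial 2-bromo-1-[4-(benzyloxy)phenyl]ethanone is treated with benzoic acid and K2CO3 in DMF to give 2-[4-(benzyloxy)phenyl]-2-oxoethyl benzoate F1. TBSOTf and Et3N in CH2Cl2 convert it into (Z)-2-[4-(benzyloxy)phenyl]-2-[(tert-butyldimethylsilyl)oxy]ethenyl benzoate F2. Mukaiyama–Michael addition of F2 to the quinone methide generated from 8 [(R)-3,3'-bis(2,4,6-triisopropylphenyl)-1,1'-binaphthyl-2,2'-diyl hydrogen phosphate, CH2Cl2, −40 °C] forms C3–C4 and, after aqueous work-up, should give (2R,3R)-2-(benzoyloxy)-1-[4-(benzyloxy)phenyl]-3-[4-(benzyloxy)-2-hydroxyphenyl]-3-(penta-O-benzylepicatechin-8-yl)propan-1-one F3, in equilibrium with its cyclic hemiketal; the diastereomers are separated here. Reductive etherification of F3 (Et3SiH, BF3·OEt2, CH2Cl2, −78 → −20 °C) closes O1–C2; hydride delivery to the cyclic oxocarbenium ion anti to the 3-benzoyloxy group should give the 2,3-cis ring of 12.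

2. Step 4. The hindered aryllithium may add sluggishly to the deactivated phenoxide aldehyde and be protonated instead, and the very electron-rich benzhydrol may ionise during purification. Fallback with reversed roles of the two rings; it sets out from 4 and returns at 8. Bromine–lithium exchange of 4 (n-BuLi, THF, −78 °C) and quenching with DMF gives 8-formyl-3,5,7,3',4'-penta-O-benzyl-(−)-epicatechin F4. 3-(Benzyloxy)phenol and EtMgBr give bromomagnesium 3-(benzyloxy)phenolate F5, which in toluene at rt undergoes chelation-directed ortho-hydroxyalkylation with F4. Attack at the ortho position para to the benzyloxy group gives 8.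

3. Step 5. Markovnikov addition or partial loss of Z selectivity (or later Z to E isomerisation) would feed the wrong alkene geometry into step 6. Fallback that sets the geometry photochemically; it sets out from 9 and returns at 10. Anti-Markovnikov hydration of 9 ([(C5H5)Ru(NCCH3)3]PF6 with 5,5'-bis(trifluoromethyl)-2,2'-bipyridine, aqueous N-methylpyrrolidone) gives 2-[4-(benzyloxy)phenyl]acetaldehyde F6. Enolisation and O-acylation (KN(SiMe3)2, THF, −78 °C; benzoyl chloride) give 10 together with (E)-2-[4-(benzyloxy)phenyl]ethenyl benzoate F7. Triplet-sensitised isomerisation of the mixture (Ir(ppy)3, tris(2-phenylpyridinato)iridium, 1 mol %, 450 nm, CH3CN) should enrich the contra-thermodynamic Z isomer 10, which is then purified by chromatography.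

**Further compounds**

F1 | step 6 | 2-[4-(benzyloxy)phenyl]-2-oxoethyl benzoate | O=C(COC(=O)c1ccccc1)c1ccc(OCc2ccccc2)cc1
F2 | step 6 | (Z)-2-[4-(benzyloxy)phenyl]-2-[(tert-butyldimethylsilyl)oxy]ethenyl benzoate | CC(C)(C)[Si](C)(C)O/C(=C\OC(=O)c1ccccc1)c1ccc(OCc2ccccc2)cc1
F3 | step 6 | (2R,3R)-2-(benzoyloxy)-1-[4-(benzyloxy)phenyl]-3-[4-(benzyloxy)-2-hydroxyphenyl]-3-[(2R,3R)-3,5,7-tris(benzyloxy)-2-[3,4-bis(benzyloxy)phenyl]chroman-8-yl]propan-1-one | O=C(c1ccc(OCc5ccccc5)cc1)[C@H](OC(=O)c5ccccc5)[C@@H](c1c(OCc5ccccc5)cc(OCc5ccccc5)c2c1O[C@H](c1ccc(OCc5ccccc5)c(OCc5ccccc5)c1)[C@H](OCc5ccccc5)C2)c1ccc(OCc5ccccc5)cc1O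
F4 | step 4 | 8-formyl-3,5,7,3',4'-penta-O-benzyl-(−)-epicatechin | O=Cc1c(OCc5ccccc5)cc(OCc5ccccc5)c2c1O[C@H](c1ccc(OCc5ccccc5)c(OCc5ccccc5)c1)[C@H](OCc5ccccc5)C2
F5 | step 4 | bromomagnesium 3-(benzyloxy)phenolate | Br[Mg]Oc1cccc(OCc2ccccc2)c1
F6 | step 5 | 2-[4-(benzyloxy)phenyl]acetaldehyde | O=CCc1ccc(OCc2ccccc2)cc1
F7 | step 5 | (E)-2-[4-(benzyloxy)phenyl]ethenyl benzoate | O=C(O/C=C/c1ccc(OCc2ccccc2)cc1)c1ccccc1
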